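**Retrosynthetic overview**
- The target (5,7-dihydroxy-6,8-dimethoxy flavone with a 3,5-dihydroxy-4-methoxyphenyl ring B) comes from tetrabenzyl ether 19 by hydrogenolysis; the C8–OMe comes from C8–Br (18) and that from the C8–H flavone 17.
- Ring C is the only ring made: 17 is cut at C8a–O1, C4a–C4 and O1–C2 into aryne 15 (from silyl triflate 10) and arylpropiolic acid 14.
- The strategy rests on O1 and C4 sitting on the adjacent ring A carbons C8a and C4a. With C8 left as C–H, the aryne C4a≡C8a has an oxygen substituent on one side only (C5), which sends the carboxylate oxygen to C8a and the acyl group to C4a.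
- Rings A and B both derive from 3,5-dihydroxy-4-methoxybenzoic acid 1 through aldehyde 4: Baeyer–Villiger oxidation, bromination and retro-Brook/triflation give 10; Ohira–Bestmann alkynylation and carboxylation give 14.

Key step: step 9

Remark: the target has no stereocentre, so no stereodescriptors are needed; flavone numbering (O1, C2–C4, C4a, C5–C8, C8a) is used for ring positions.

**Route**

Step 1
Reactants: 1 3,5-dihydroxy-4-methoxybenzoic acid
Product: 2 benzyl 3,5-bis(benzyloxy)-4-methoxybenzoate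
Conditions: BnBr (3.5 equiv), K2CO3 (4 equiv), DMF, 60 °C
Reagents that add atoms: benzyl bromide, BrCc1ccccc1
Why: Williamson O-alkylation of both phenoxides and SN2 alkylation of the carboxylate run together under K2CO3 in DMF, so one operation masks all three acidic groups and leaves the 4-OMe untouched.

Step 2
Reactants: 2 benzyl 3,5-bis(benzyloxy)-4-methoxybenzoate
Product: 3 [3,5-bis(benzyloxy)-4-methoxyphenyl]methanol
Conditions: LiAlH4, THF, 0 °C to rt; aqueous NaOH work-up
Reagents that add atoms: none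
Why: Hydride reduction of the benzyl ester with LiAlH4 should give the primary benzylic alcohol, while aryl benzyl and aryl methyl ethers are inert to hydride.

Step 3
Reactants: 3 [3,5-bis(benzyloxy)-4-methoxyphenyl]methanol
Product: 4 3,5-bis(benzyloxy)-4-methoxybenzaldehyde
Conditions: activated MnO2 (excess), CH2Cl2, rt
Reagents that add atoms: none
Why: Activated MnO2 oxidises benzylic alcohols selectively to aldehydes without over-oxidation and does not touch the ethers.

Step 4
Reactants: 4 3,5-bis(benzyloxy)-4-methoxybenzaldehyde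
Product: 6 3,5-bis(benzyloxy)-4-methoxyphenol, via aryl formate 5 (not isolated)
Conditions: mCPBA (1.3 equiv), CH2Cl2, 0 °C to rt; then K2CO3 (cat.), MeOH, rt
Reagents that add atoms: 3-chloroperoxybenzoic acid (mCPBA), OOC(=O)c1cccc(Cl)c1
Why: Baeyer–Villiger oxidation of this electron-rich benzaldehyde should proceed with aryl migration to the formate, which mild methanolysis cleaves to the phenol; the peracid variant is used because a hydrogen peroxide/base Dakin oxidation needs a free ortho- or para-hydroxyl group.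

Step 5
Reactants: 6 3,5-bis(benzyloxy)-4-methoxyphenol
Product: 7 3,5-bis(benzyloxy)-2-bromo-4-methoxyphenol
Conditions: NBS (1.0 equiv), CH2Cl2, −40 to 0 °C, dark
Reagents that add atoms: N-bromosuccinimide, O=C1CCC(=O)N1Br
Why: Electrophilic aromatic bromination with one equivalent of NBS should occur ortho to the hydroxyl group, and since the para position carries OMe and the two ortho positions are equivalent by symmetry only one monobromide can form.

Step 6
Reactants: 7 3,5-bis(benzyloxy)-2-bromo-4-methoxyphenol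
Product: 10 3,5-bis(benzyloxy)-4-methoxy-2-(trimethylsilyl)phenyl trifluoromethanesulfonate, via silyl ether 8 (not isolated), via lithium phenoxide 9 (not isolated)
Conditions: HMDS, THF, 70 °C, then concentrate; n-BuLi (1.1 equiv), THF, −100 to −80 °C; Tf2O (1.2 equiv), −100 to −80 °C
Reagents that add atoms: hexamethyldisilazane, C[Si](C)(C)N[Si](C)(C)C; trifluoromethanesulfonic anhydride, O=S(=O)(OS(=O)(=O)C(F)(F)F)C(F)(F)F
Why: O-silylation, bromine–lithium exchange and 1,3 O→C silyl shift (retro-Brook rearrangement) should place the silyl group on carbon and release a lithium phenoxide that Tf2O sulfonylates in the same flask, the standard one-pot entry to o-silylaryl triflates.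

Step 7
Reactants: 4 3,5-bis(benzyloxy)-4-methoxybenzaldehyde; 11 dimethyl (1-diazo-2-oxopropyl)phosphonate
Product: 12 1,3-bis(benzyloxy)-5-ethynyl-2-methoxybenzene
Conditions: 11 (1.3 equiv), K2CO3 (2 equiv), MeOH/THF, rt
Reagents that add atoms: dimethyl (1-diazo-2-oxopropyl)phosphonate (11), COP(=O)(OC)C(=[N+]=[N-])C(C)=O
Why: Ohira–Bestmann alkynylation: methanolysis of 11 gives the diazomethylphosphonate anion, which adds to the non-enolisable aldehyde in a Horner–Wadsworth–Emmons manner, and the diazoalkene loses N2 with 1,2-hydrogen shift to give the terminal alkyne under conditions mild enough for the benzyl ethers.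

Step 8
Reactants: 12 1,3-bis(benzyloxy)-5-ethynyl-2-methoxybenzene
Product: 14 3-[3,5-bis(benzyloxy)-4-methoxyphenyl]prop-2-ynoic acid, via lithium acetylide 13 (not isolated)
Conditions: n-BuLi (1.05 equiv), THF, −78 °C; CO2; aqueous HCl
Reagents that add atoms: carbon dioxide, O=C=O
Why: Deprotonation of the terminal alkyne, by far the most acidic C–H, and carboxylation of the lithium acetylide with CO2 is a standard route to arylpropiolic acids.

Step 9
Reactants: 10 3,5-bis(benzyloxy)-4-methoxy-2-(trimethylsilyl)phenyl trifluoromethanesulfonate; 14 3-[3,5-bis(benzyloxy)-4-methoxyphenyl]prop-2-ynoic acid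
Product: 17 5,7-bis(benzyloxy)-2-[3,5-bis(benzyloxy)-4-methoxyphenyl]-6-methoxy-4H-chromen-4-one, via aryne 15 (not isolated), via ynone phenoxide 16 (not isolated)
Conditions: 10 (1.5 equiv), CsF (4 equiv), THF, sealed tube, 125 °C
Reagents that add atoms: none
Why: Fluoride removes the trimethylsilyl group of 10 and expels triflate to give aryne 15 (C4a≡C8a) while 14 is present as its cesium carboxylate; the carboxylate oxygen adds to C8a, the terminus remote from the C5 benzyloxy group, because the distorted 3-alkoxyaryne is more electrophilic there and the aryl anion that develops on C4a is stabilised inductively by the adjacent C5–O bond. The C4a anion then attacks the ester carbonyl (4-exo-trig) to give a benzoxetene alkoxide that opens to the o-acyl phenoxide 16, which amounts to insertion of the aryne into the acid C–O bond and forms C8a–O1 and C4a–C4. The closest known reaction type is the fluoride-induced insertion of arynes into carboxylic acid C–O bonds, which gives o-hydroxyaryl ketones and, from arylpropiolic acids, flavones. Ring C is closed by 6-endo-dig oxa-Michael addition of the phenoxide oxygen to the ynone β-carbon (O1–C2), and the resulting allenolate is protonated at C3 by the hydrogen fluoride equivalent released when the acid was deprotonated. No stereocentre is formed; the step needs oxygen at C8a and acyl at C4a, which the single flanking C5 alkoxy group secures, acyl transfer faster than protonation of the aryl anion, which the high temperature and low standing proton concentration favour, and 6-endo over 5-exo closure, which a cesium phenoxide in aprotic THF favours.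

Step 10
Reactants: 17 5,7-bis(benzyloxy)-2-[3,5-bis(benzyloxy)-4-methoxyphenyl]-6-methoxy-4H-chromen-4-one
Product: 18 5,7-bis(benzyloxy)-2-[3,5-bis(benzyloxy)-4-methoxyphenyl]-8-bromo-6-methoxy-4H-chromen-4-one
Conditions: NBS (1.05 equiv), DMF, 0 °C to rt, dark
Reagents that add atoms: N-bromosuccinimide, O=C1CCC(=O)N1Br
Why: Electrophilic aromatic bromination should go to C8, the one unsubstituted carbon of ring A, which is ortho to the C7 benzyloxy group and O1 and para to the C5 benzyloxy group, whereas C3 and the ring B positions are deactivated by conjugation with the pyranone carbonyl.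

Step 11
Reactants: 18 5,7-bis(benzyloxy)-2-[3,5-bis(benzyloxy)-4-methoxyphenyl]-8-bromo-6-methoxy-4H-chromen-4-one
Product: 19 5,7-bis(benzyloxy)-2-[3,5-bis(benzyloxy)-4-methoxyphenyl]-6,8-dimethoxy-4H-chromen-4-one
Conditions: NaOMe (excess, in MeOH), CuBr (20 mol %), DMF, 110 °C
Reagents that add atoms: sodium methoxide, [Na+].[O-]C
Why: Ullmann-type copper-catalysed methoxylation replaces aryl bromides flanked by alkoxy groups with methoxide, a substitution established on 8-bromo-polyalkoxyflavones, and any partial loss of a benzyl group here would be harmless because all four are removed in the next step.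

Step 12
Reactants: 19 5,7-bis(benzyloxy)-2-[3,5-bis(benzyloxy)-4-methoxyphenyl]-6,8-dimethoxy-4H-chromen-4-one
Product: 20 5,7-dihydroxy-2-(3,5-dihydroxy-4-methoxyphenyl)-6,8-dimethoxy-4H-chromen-4-one
Conditions: H2 (1 atm), 10% Pd/C, EtOAc/MeOH, rt
Reagents that add atoms: none
Why: Catalytic hydrogenolysis over Pd/C should cleave the four benzylic C–O bonds at room temperature and atmospheric pressure, conditions under which the conjugated C2=C3 bond of a flavone and the aryl methyl ethers are retained.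

**Compound list**

1 | 3,5-dihydroxy-4-methoxybenzoic acid | COc1c(O)cc(C(=O)O)cc1O | starting material
2 | benzyl 3,5-bis(benzyloxy)-4-methoxybenzoate | COc1c(OCc2ccccc2)cc(C(=O)OCc2ccccc2)cc1OCc1ccccc1 | intermediate
3 | [3,5-bis(benzyloxy)-4-methoxyphenyl]methanol | COc1c(OCc2ccccc2)cc(CO)cc1OCc1ccccc1 | intermediate
4 | 3,5-bis(benzyloxy)-4-methoxybenzaldehyde | COc1c(OCc2ccccc2)cc(C=O)cc1OCc1ccccc1 | intermediate
5 | 3,5-bis(benzyloxy)-4-methoxyphenyl formate (not isolated) | COc1c(OCc2ccccc2)cc(OC=O)cc1OCc1ccccc1 | intermediate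
6 | 3,5-bis(benzyloxy)-4-methoxyphenol | COc1c(OCc2ccccc2)cc(O)cc1OCc1ccccc1 | intermediate
7 | 3,5-bis(benzyloxy)-2-bromo-4-methoxyphenol | COc1c(OCc2ccccc2)cc(O)c(Br)c1OCc1ccccc1 | intermediate
8 | [3,5-bis(benzyloxy)-2-bromo-4-methoxyphenoxy]trimethylsilane (not isolated) | COc1c(OCc2ccccc2)cc(O[Si](C)(C)C)c(Br)c1OCc1ccccc1 | intermediate
9 | lithium 3,5-bis(benzyloxy)-4-methoxy-2-(trimethylsilyl)phenoxide (not isolated) | COc1c(OCc2ccccc2)cc([O-])c([Si](C)(C)C)c1OCc1ccccc1.[Li+] | intermediate
10 | 3,5-bis(benzyloxy)-4-methoxy-2-(trimethylsilyl)phenyl trifluoromethanesulfonate | COc1c(OCc2ccccc2)cc(OS(=O)(=O)C(F)(F)F)c([Si](C)(C)C)c1OCc1ccccc1 | intermediate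
11 | dimethyl (1-diazo-2-oxopropyl)phosphonate | COP(=O)(OC)C(=[N+]=[N-])C(C)=O | starting material
12 | 1,3-bis(benzyloxy)-5-ethynyl-2-methoxybenzene | COc1c(OCc2ccccc2)cc(C#C)cc1OCc1ccccc1 | intermediate
13 | lithium [3,5-bis(benzyloxy)-4-methoxyphenyl]acetylide (not isolated) | [Li+].[C-]#Cc1cc(OCc2ccccc2)c(OC)c(OCc2ccccc2)c1 | intermediate
14 | 3-[3,5-bis(benzyloxy)-4-methoxyphenyl]prop-2-ynoic acid | COc1c(OCc2ccccc2)cc(C#CC(=O)O)cc1OCc1ccccc1 | intermediate
15 | 3,5-bis(benzyloxy)-4-methoxy-1,2-didehydrobenzene (aryne, not isolated) | COC1=C(OCc2ccccc2)C#CC=C1OCc1ccccc1 | intermediate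
16 | cesium 3,5-bis(benzyloxy)-2-{3-[3,5-bis(benzyloxy)-4-methoxyphenyl]prop-2-ynoyl}-4-methoxyphenoxide (not isolated) | COc1c(OCc2ccccc2)cc([O-])c(C(=O)C#Cc2cc(OCc3ccccc3)c(OC)c(OCc3ccccc3)c2)c1OCc1ccccc1.[Cs+] | intermediate
17 | 5,7-bis(benzyloxy)-2-[3,5-bis(benzyloxy)-4-methoxyphenyl]-6-methoxy-4H-chromen-4-one | COc1c(OCc2ccccc2)cc(-c2cc(=O)c3c(OCc4ccccc4)c(OC)c(OCc4ccccc4)cc3o2)cc1OCc1ccccc1 | intermediate
18 | 5,7-bis(benzyloxy)-2-[3,5-bis(benzyloxy)-4-methoxyphenyl]-8-bromo-6-methoxy-4H-chromen-4-one | COc1c(OCc2ccccc2)cc(-c2cc(=O)c3c(OCc4ccccc4)c(OC)c(OCc4ccccc4)c(Br)c3o2)cc1OCc1ccccc1 | intermediate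
19 | 5,7-bis(benzyloxy)-2-[3,5-bis(benzyloxy)-4-methoxyphenyl]-6,8-dimethoxy-4H-chromen-4-one | COc1c(OCc2ccccc2)cc(-c2cc(=O)c3c(OCc4ccccc4)c(OC)c(OCc4ccccc4)c(OC)c3o2)cc1OCc1ccccc1 | intermediate
20 | 5,7-dihydroxy-2-(3,5-dihydroxy-4-methoxyphenyl)-6,8-dimethoxy-4H-chromen-4-one | COc1c(O)cc(-c2cc(=O)c3c(O)c(OC)c(O)c(OC)c3o2)cc1O | target

**Step count**

Total: 12 steps. Longest linear sequence: 10 steps (steps 1, 2, 3, 4, 5, 6, 9, 10, 11, 12).

**Steps most likely to fail**

1. Step 9. The C4a aryl anion may be protonated before acyl transfer, which would stop the sequence at the aryl propiolate ester. The propiolate may also lose CO2 at the reaction temperature, and the phenoxide may close 5-exo to the aurone. The fallback builds the ynone stepwise by carbonyl addition; it sets out from 7 and 12 and comes back at 17. Bromophenol 7 would be protected (MOMCl, iPr2NEt, CH2Cl2) as 1,3-bis(benzyloxy)-4-bromo-2-methoxy-5-(methoxymethoxy)benzene F1. Bromine–lithium exchange (n-BuLi, THF, −78 °C) and formylation with DMF would give 2,4-bis(benzyloxy)-3-methoxy-6-(methoxymethoxy)benzaldehyde F2. Lithium acetylide 13, made from 12 as in step 8, would add to F2 to give racemic 1-[2,4-bis(benzyloxy)-3-methoxy-6-(methoxymethoxy)phenyl]-3-[3,5-bis(benzyloxy)-4-methoxyphenyl]prop-2-yn-1-ol F3. MnO2 in CH2Cl2 would oxidise it to 1-[2,4-bis(benzyloxy)-3-methoxy-6-(methoxymethoxy)phenyl]-3-[3,5-bis(benzyloxy)-4-methoxyphenyl]prop-2-yn-1-one F4. HCl in MeOH/THF would remove the acetal to give 1-[2,4-bis(benzyloxy)-6-hydroxy-3-methoxyphenyl]-3-[3,5-bis(benzyloxy)-4-methoxyphenyl]prop-2-yn-1-one F5, and K2CO3 in acetone would close it 6-endo to 17.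

2. Step 11. Substitution at the doubly ortho-substituted C8 may be slow, the C8–Br bond may be reduced, and methoxide may open the pyranone at the reaction temperature. The fallback forms the C8–O bond through boron; it sets out from 18 and comes back at 19. Miyaura borylation of 18 (B2pin2, PdCl2(dppf), KOAc, dioxane, 90 °C) would give 5,7-bis(benzyloxy)-2-[3,5-bis(benzyloxy)-4-methoxyphenyl]-6-methoxy-8-(4,4,5,5-tetramethyl-1,3,2-dioxaborolan-2-yl)-4H-chromen-4-one F6. Oxidation with NaBO3·4H2O in THF/water would give 5,7-bis(benzyloxy)-2-[3,5-bis(benzyloxy)-4-methoxyphenyl]-8-hydroxy-6-methoxy-4H-chromen-4-one F7, and MeI with K2CO3 in acetone would methylate it to 19.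

3. Step 6. Bromine–lithium exchange at the congested carbon may be incomplete, the aryllithium may be quenched before the silyl shift (loss of bromine without C-silylation), and triflation of the hindered phenoxide may be slow. The fallback installs silicon by carbamate-directed ortho-metalation with an external silyl chloride; it sets out from 6 and comes back at 10. Phenol 6 would be converted with isopropyl isocyanate and catalytic Et3N into 3,5-bis(benzyloxy)-4-methoxyphenyl N-(propan-2-yl)carbamate F8. N-silylation in situ (TBSOTf, TMEDA, Et2O), ortho-lithiation (n-BuLi, TMEDA, −78 °C) between the carbamate and the benzyloxy group, TMSCl quench and aqueous work-up would give 3,5-bis(benzyloxy)-4-methoxy-2-(trimethylsilyl)phenyl N-(propan-2-yl)carbamate F9. DBU and Et2NH in MeCN at 40 °C would release 3,5-bis(benzyloxy)-4-methoxy-2-(trimethylsilyl)phenol F10, which PhNTf2 in the same flask would convert into 10.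

**Further compounds**

F1 | step 9 | 1,3-bis(benzyloxy)-4-bromo-2-methoxy-5-(methoxymethoxy)benzene | COCOc1cc(OCc2ccccc2)c(OC)c(OCc2ccccc2)c1Br
F2 | step 9 | 2,4-bis(benzyloxy)-3-methoxy-6-(methoxymethoxy)benzaldehyde | COCOc1cc(OCc2ccccc2)c(OC)c(OCc2ccccc2)c1C=O
F3 | step 9 | rac-1-[2,4-bis(benzyloxy)-3-methoxy-6-(methoxymethoxy)phenyl]-3-[3,5-bis(benzyloxy)-4-methoxyphenyl]prop-2-yn-1-ol | COCOc1cc(OCc2ccccc2)c(OC)c(OCc2ccccc2)c1C(O)C#Cc1cc(OCc2ccccc2)c(OC)c(OCc2ccccc2)c1
F4 | step 9 | 1-[2,4-bis(benzyloxy)-3-methoxy-6-(methoxymethoxy)phenyl]-3-[3,5-bis(benzyloxy)-4-methoxyphenyl]prop-2-yn-1-one | COCOc1cc(OCc2ccccc2)c(OC)c(OCc2ccccc2)c1C(=O)C#Cc1cc(OCc2ccccc2)c(OC)c(OCc2ccccc2)c1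
F5 | step 9 | 1-[2,4-bis(benzyloxy)-6-hydroxy-3-methoxyphenyl]-3-[3,5-bis(benzyloxy)-4-methoxyphenyl]prop-2-yn-1-one | COc1c(OCc2ccccc2)cc(O)c(C(=O)C#Cc2cc(OCc3ccccc3)c(OC)c(OCc3ccccc3)c2)c1OCc1ccccc1
F6 | step 11 | 5,7-bis(benzyloxy)-2-[3,5-bis(benzyloxy)-4-methoxyphenyl]-6-methoxy-8-(4,4,5,5-tetramethyl-1,3,2-dioxaborolan-2-yl)-4H-chromen-4-one | COc1c(OCc2ccccc2)cc(-c2cc(=O)c3c(OCc4ccccc4)c(OC)c(OCc4ccccc4)c(B4OC(C)(C)C(C)(C)O4)c3o2)cc1OCc1ccccc1
F7 | step 11 | 5,7-bis(benzyloxy)-2-[3,5-bis(benzyloxy)-4-methoxyphenyl]-8-hydroxy-6-methoxy-4H-chromen-4-one | COc1c(OCc2ccccc2)cc(-c2cc(=O)c3c(OCc4ccccc4)c(OC)c(OCc4ccccc4)c(O)c3o2)cc1OCc1ccccc1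
F8 | step 6 | 3,5-bis(benzyloxy)-4-methoxyphenyl N-(propan-2-yl)carbamate | CC(C)NC(=O)Oc1cc(OCc2ccccc2)c(OC)c(OCc2ccccc2)c1
F9 | step 6 | 3,5-bis(benzyloxy)-4-methoxy-2-(trimethylsilyl)phenyl N-(propan-2-yl)carbamate | CC(C)NC(=O)Oc1cc(OCc2ccccc2)c(OC)c(OCc2ccccc2)c1[Si](C)(C)C
F10 | step 6 | 3,5-bis(benzyloxy)-4-methoxy-2-(trimethylsilyl)phenol | COc1c(OCc2ccccc2)cc(O)c([Si](C)(C)C)c1OCc1ccccc1
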